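**Strategy**

The target is cut through the cyclopentene ring that joins the chromone to the 7-oxabenzonorbornane: its two exo, cis bonds (chromone C2–CH and carbinol carbon–CH) mark the former strained C=C of a 1-aryl-oxabenzonorbornadiene. In the key step zerovalent palladium inserts into the mixed anhydride of a chromone-3-carboxylic acid, the acylpalladium adds exo across that alkene, and palladation of the chromone C2–H followed by reductive elimination forms the C2–CH bond, closing the five-membered ring. Two fully elaborated halves are thereby joined and both ring-fusion stereocentres set; the resulting ketone is later converted, from its convex face, into the tertiary hydroxy ester.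

Key step: step 16

Assumptions: TBS = tert-butyldimethylsilyl, MOM = methoxymethyl. (R)-p-Tolyl vinyl sulfoxide 12 is taken as a catalogue reagent. The side-chain tertiary alcohol is carried unprotected, so each organometallic step uses one extra equivalent of base.

**Route**

Step 1
Reactants: 1 4-hydroxy-3-methylbenzaldehyde; 2 4-bromo-2-methylbutan-2-ol
Product: 3 4-(3-hydroxy-3-methylbutoxy)-3-methylbenzaldehyde
Conditions: K2CO3, DMF, 70 °C
Reagents that add atoms: none
Why: Williamson ether synthesis, in which the phenoxide (the only acidic OH) displaces the primary bromide while the tertiary alcohol of 2 stays inert.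

Step 2
Reactants: 3 4-(3-hydroxy-3-methylbutoxy)-3-methylbenzaldehyde
Product: 5 4-(3-hydroxy-3-methylbutoxy)-3-methylphenol, via aryl formate 4 (not isolated)
Conditions: mCPBA, CH2Cl2, rt; then K2CO3 (cat.), MeOH
Reagents that add atoms: 3-chloroperoxybenzoic acid, OOC(=O)c1cccc(Cl)c1
Why: Dakin-type Baeyer–Villiger oxidation, in which the electron-rich 4-alkoxyaryl group migrates to give the aryl formate, which is then methanolysed to the phenol.

Step 3
Reactants: 5 4-(3-hydroxy-3-methylbutoxy)-3-methylphenol
Product: 6 2-bromo-4-(3-hydroxy-3-methylbutoxy)-5-methylphenol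
Conditions: NBS, MeCN, −20 to 0 °C
Reagents that add atoms: N-bromosuccinimide, O=C1CCC(=O)N1Br
Why: Electrophilic aromatic bromination ortho to the free phenol (para position blocked), at the ortho site that is not flanked by the methyl-bearing carbon and lies para to it.

Step 4
Reactants: 6 2-bromo-4-(3-hydroxy-3-methylbutoxy)-5-methylphenol
Product: 7 4-[4-bromo-5-(TBS-oxy)-2-methylphenoxy]-2-methylbutan-2-ol
Conditions: TBSCl, imidazole, DMF, rt
Reagents that add atoms: tert-butyldimethylsilyl chloride, C[Si](C)(Cl)C(C)(C)C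
Why: Imidazole-promoted silylation of the phenol, which the hindered tertiary alcohol does not undergo with the silyl chloride.

Step 5
Reactants: 7 4-[4-bromo-5-(TBS-oxy)-2-methylphenoxy]-2-methylbutan-2-ol
Product: 8 2-bromo-3-(TBS-oxy)-6-(3-hydroxy-3-methylbutoxy)-5-methylbenzaldehyde
Conditions: LiN(i-Pr)2 (2.2 equiv), THF, −78 °C; DMF; H2O
Reagents that add atoms: N,N-dimethylformamide, CN(C)C=O
Why: Directed ortho-metalation, in which the amide base (after forming the side-chain alkoxide) removes the ring proton flanked by bromine and the alkoxy oxygen, and the aryllithium is formylated at −78 °C, below the onset of aryne formation.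

Step 6
Reactants: 9 2,6-dihydroxybenzaldehyde
Product: 10 2,6-bis(TBS-oxy)benzaldehyde
Conditions: TBSOTf, 2,6-lutidine, CH2Cl2, 0 °C
Reagents that add atoms: tert-butyldimethylsilyl triflate, C[Si](C)(OS(=O)(=O)C(F)(F)F)C(C)(C)C
Why: Standard silyl ether formation, with the triflate chosen because both phenols are hydrogen-bonded to the aldehyde.

Step 7
Reactants: 8 2-bromo-3-(TBS-oxy)-6-(3-hydroxy-3-methylbutoxy)-5-methylbenzaldehyde; 10 2,6-bis(TBS-oxy)benzaldehyde
Product: 11 3-[2,6-bis(TBS-oxy)phenyl]-4-(TBS-oxy)-7-(3-hydroxy-3-methylbutoxy)-6-methyl-1,3-dihydro-2-benzofuran-1-ol (lactol, diastereomer mixture)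
Conditions: LiN(Me)CH2CH2NMe2 (2.1 equiv, from the amine and n-BuLi), THF, −20 °C; n-BuLi (1.1 equiv), −78 °C; 10, −78 °C; H2O at −78 °C
Reagents that add atoms: none
Why: In situ masking of the aldehyde as its lithium alpha-amino alkoxide, bromine–lithium exchange and 1,2-addition of the aryllithium to 10, after which the cold quench (to forestall silyl migration to the alkoxide) releases the aldehyde, which closes with the new benzylic alcohol to the lactol whose stereocentres are erased in step 8.

Step 8
Reactants: 11 lactol; 12 (R)-p-tolyl vinyl sulfoxide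
Product: 14 endo sulfoxide Diels–Alder adduct (sulfinyl on the CH next to the H-bearing bridgehead; bridgeheads as in 15), via isobenzofuran 13 (not isolated)
Conditions: 12 (3 equiv), AcOH (10 mol %), toluene, 70 °C; chromatographic separation of diastereomers
Reagents that add atoms: none
Why: Acid-catalysed dehydration of the lactol gives the very reactive 1-aryl-isobenzofuran, which undergoes Diels–Alder addition to the vinyl sulfoxide (sulfinyl remote from the hindered aryl bridgehead), and because the sulfur is enantiopure the two bridgehead series are diastereomers, so the adducts with the target's bridgehead configuration are separated and taken on, all of them converging on 15.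

Step 9
Reactants: 14 sulfoxide adduct
Product: 15 (1S,4R)-1-[2,6-bis(TBS-oxy)phenyl]-8-(TBS-oxy)-5-(3-hydroxy-3-methylbutoxy)-6-methyl-1,4-dihydro-1,4-epoxynaphthalene
Conditions: toluene, 110 °C, solid NaHCO3 (buffer)
Reagents that add atoms: none
Why: Thermal syn-elimination of the sulfoxide with the cis hydrogen of the neighbouring CH2 (the vinyl sulfoxide acting as an acetylene equivalent), which leaves both bridgehead stereocentres untouched.

Step 10
Reactants: 16 3,5-dihydroxybenzyl alcohol
Product: 17 1,3-bis(methoxymethoxy)-5-[(methoxymethoxy)methyl]benzene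
Conditions: NaH, MOMCl, THF/DMF, 0 °C to rt
Reagents that add atoms: chloromethyl methyl ether, COCCl
Why: Williamson-type alkylation of all three hydroxyls, the two aryl MOM ethers serving as directing groups for step 11.

Step 11
Reactants: 17 tris-MOM ether
Product: 18 1-{2,6-bis(methoxymethoxy)-4-[(methoxymethoxy)methyl]phenyl}ethan-1-one
Conditions: n-BuLi, THF, 0 °C; N-methoxy-N-methylacetamide, −78 to 0 °C; H2O
Reagents that add atoms: N-methoxy-N-methylacetamide, CC(=O)N(C)OC
Why: Directed ortho-metalation at the position flanked by two MOM-oxy groups, followed by Weinreb ketone synthesis, which stops at the ketone.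

Step 12
Reactants: 18 MOM-protected acetophenone
Product: 19 1-[2,6-dihydroxy-4-(hydroxymethyl)phenyl]ethan-1-one
Conditions: HCl (cat.), MeOH, 50 °C
Reagents that add atoms: none
Why: Acid-catalysed acetal exchange with methanol removes the three MOM groups.

Step 13
Reactants: 19 triol
Product: 20 1-{4-[(TBS-oxy)methyl]-2,6-dihydroxyphenyl}ethan-1-one
Conditions: TBSCl (1.05 equiv), imidazole, DMF, 0 °C
Reagents that add atoms: tert-butyldimethylsilyl chloride, C[Si](C)(Cl)C(C)(C)C
Why: Selective silylation of the primary benzylic alcohol, the two phenols being hydrogen-bonded to the ketone and hindered.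

Step 14
Reactants: 20 silyl ether
Product: 22 7-[(TBS-oxy)methyl]-5-hydroxy-3-iodo-4H-chromen-4-one, via enaminone 21 (not isolated)
Conditions: Me2NCH(OMe)2, toluene, 80 °C; then I2, CHCl3, rt
Reagents that add atoms: N,N-dimethylformamide dimethyl acetal, COC(OC)N(C)C; iodine, II
Why: Condensation of the methyl ketone to the enaminone, then iodine-induced chromone cyclization (iodination of the enaminone alpha carbon, conjugate attack by one of the two equivalent phenols and loss of dimethylamine).

Step 15
Reactants: 22 3-iodochromone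
Product: 23 7-[(TBS-oxy)methyl]-5-hydroxy-4-oxo-4H-chromene-3-carboxylic acid
Conditions: Pd(OAc)2 (5 mol %), Xantphos (5 mol %), CO (1 atm), H2O, Et3N, DMF, 60 °C; mild acid work-up
Reagents that add atoms: carbon monoxide, [C-]#[O+]; water, O
Why: Palladium-catalysed hydroxycarbonylation of the vinylic iodide (oxidative addition, CO insertion, hydrolysis of the acylpalladium).

Step 16
Reactants: 23 chromone-3-carboxylic acid; 15 oxabenzonorbornadiene
Product: 25 silyl-protected cyclopenta[b]chromene-1,9-dione (exo,cis-fused to the oxabenzonorbornane), via mixed pivalic anhydride 24 (not isolated)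
Conditions: pivalic anhydride (1.5 equiv), Pd(OAc)2 (10 mol %), PCy3 (20 mol %), toluene, 90 °C
Reagents that add atoms: none
Why: Proposed new method: the mixed anhydride 24 adds oxidatively to zerovalent palladium at its less hindered acyl C–O bond, and the acylpalladium pivalate adds syn across the strained alkene of 15 from the exo face, the migrating acyl group taking the alkene carbon remote from the aryl-bearing bridgehead and palladium the adjacent one; the closest known reactions are the palladium-catalysed carboacylation of norbornenes with acyl electrophiles and the Catellani-type C–H palladation by an alkylpalladium that has no syn beta hydrogen. The alkylpalladium then metalates the acidic chromone C2–H by pivalate-assisted concerted metalation–deprotonation, and reductive elimination from the six-membered palladacycle forms the C2–C(sp3) bond, closing the cyclopentenone in a mode (formally 5-endo) that direct radical or ionic attack on C2 could not deliver. Both new stereocentres (the two ring-fusion CH) follow from syn, exo addition and retention in the reductive elimination, so the ring is cis-fused on the face of the oxygen bridge as in the target, with the absolute sense relayed from the bridgeheads of 15. The step needs regioselective acylpalladation (secured by the steric difference between the quaternary and the CH bridgehead), C–H palladation faster than beta-oxygen elimination (favoured by a neutral, halide-free palladium pivalate) and no decarbonylation (moderate temperature).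

Step 17
Reactants: 25 dione
Product: 26 tertiary alcohol carrying a 1-methoxyvinyl group on the former ketone carbon (OH on the concave face)
Conditions: methyl vinyl ether, t-BuLi, THF, −78 to 0 °C; CeCl3, −78 °C; 25 (reagent 4 equiv), −78 °C; H2O
Reagents that add atoms: methyl vinyl ether (as 1-methoxyvinyllithium), COC=C
Why: 1,2-Addition of a weakly basic organocerium reagent to the cyclopentenone carbonyl from the convex face (the face of the two ring-fusion hydrogens, anti to the oxygen-bridged bicycle), which places the OH on the concave face as in the target, while the chromone carbonyl is shielded as its chelated 5-phenoxide and the beta carbon is fully substituted.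

Step 18
Reactants: 26 enol ether
Product: 27 tetra-TBS-protected aspergichromone A
Conditions: O3, CH2Cl2/MeOH, −78 °C (indicator end point); then Me2S
Reagents that add atoms: ozone, [O-][O+]=O
Why: Ozonolysis of the electron-rich enol ether, by far the most reactive alkene present, turns C(OMe)=CH2 directly into the methyl ester without touching the new stereocentre.

Step 19
Reactants: 27 protected target
Product: 28 aspergichromone A
Conditions: HF·pyridine, pyridine, THF, 0 °C to rt
Reagents that add atoms: none
Why: Fluoride-mediated cleavage of the four Si–O bonds under buffered conditions that should spare the acid-sensitive bridging ether, the methyl ester and the chromone.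

**Compound list**

1 | 4-hydroxy-3-methylbenzaldehyde | Cc1cc(C=O)ccc1O | starting material
2 | 4-bromo-2-methylbutan-2-ol | CC(C)(O)CCBr | starting material
3 | 4-(3-hydroxy-3-methylbutoxy)-3-methylbenzaldehyde | Cc1cc(C=O)ccc1OCCC(C)(C)O | intermediate
4 | 4-(3-hydroxy-3-methylbutoxy)-3-methylphenyl formate | Cc1cc(OC=O)ccc1OCCC(C)(C)O | intermediate
5 | 4-(3-hydroxy-3-methylbutoxy)-3-methylphenol | Cc1cc(O)ccc1OCCC(C)(C)O | intermediate
6 | 2-bromo-4-(3-hydroxy-3-methylbutoxy)-5-methylphenol | Cc1cc(O)c(Br)cc1OCCC(C)(C)O | intermediate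
7 | 4-[4-bromo-5-(TBS-oxy)-2-methylphenoxy]-2-methylbutan-2-ol | Cc1cc(O[Si](C)(C)C(C)(C)C)c(Br)cc1OCCC(C)(C)O | intermediate
8 | 2-bromo-3-(TBS-oxy)-6-(3-hydroxy-3-methylbutoxy)-5-methylbenzaldehyde | Cc1cc(O[Si](C)(C)C(C)(C)C)c(Br)c(C=O)c1OCCC(C)(C)O | intermediate
9 | 2,6-dihydroxybenzaldehyde | O=Cc1c(O)cccc1O | starting material
10 | 2,6-bis(TBS-oxy)benzaldehyde | O=Cc1c(O[Si](C)(C)C(C)(C)C)cccc1O[Si](C)(C)C(C)(C)C | intermediate
11 | lactol: 3-[2,6-bis(TBS-oxy)phenyl]-4-(TBS-oxy)-7-(3-hydroxy-3-methylbutoxy)-6-methyl-1,3-dihydro-2-benzofuran-1-ol (diastereomer mixture) | OC1OC(c2c(O[Si](C)(C)C(C)(C)C)cccc2O[Si](C)(C)C(C)(C)C)c2c(O[Si](C)(C)C(C)(C)C)cc(C)c(OCCC(C)(C)O)c21 | intermediate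
12 | (R)-p-tolyl vinyl sulfoxide | C=C[S@@](=O)c1ccc(C)cc1 | starting material
13 | 1-[2,6-bis(TBS-oxy)phenyl]-7-(TBS-oxy)-4-(3-hydroxy-3-methylbutoxy)-5-methyl-2-benzofuran (isobenzofuran) | CC(C)(O)CCOc1c(C)cc(O[Si](C)(C)C(C)(C)C)c2c(-c3c(O[Si](C)(C)C(C)(C)C)cccc3O[Si](C)(C)C(C)(C)C)occ12 | intermediate
14 | 1-[2,6-bis(TBS-oxy)phenyl]-8-(TBS-oxy)-5-(3-hydroxy-3-methylbutoxy)-6-methyl-3-endo-[(R)-p-tolylsulfinyl]-1,2,3,4-tetrahydro-1,4-epoxynaphthalene, bridgeheads as in 15 | C1[C@H]([S@@](=O)c3ccc(C)cc3)[C@H]2O[C@]1(c1c(O[Si](C)(C)C(C)(C)C)cccc1O[Si](C)(C)C(C)(C)C)c1c(O[Si](C)(C)C(C)(C)C)cc(C)c(OCCC(C)(C)O)c12 | intermediate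
15 | (1S,4R)-1-[2,6-bis(TBS-oxy)phenyl]-8-(TBS-oxy)-5-(3-hydroxy-3-methylbutoxy)-6-methyl-1,4-dihydro-1,4-epoxynaphthalene | C1=C[C@H]2O[C@]1(c1c(O[Si](C)(C)C(C)(C)C)cccc1O[Si](C)(C)C(C)(C)C)c1c(O[Si](C)(C)C(C)(C)C)cc(C)c(OCCC(C)(C)O)c12 | intermediate
16 | 3,5-dihydroxybenzyl alcohol | OCc1cc(O)cc(O)c1 | starting material
17 | 1,3-bis(methoxymethoxy)-5-[(methoxymethoxy)methyl]benzene | COCOCc1cc(OCOC)cc(OCOC)c1 | intermediate
18 | 1-{2,6-bis(methoxymethoxy)-4-[(methoxymethoxy)methyl]phenyl}ethan-1-one | CC(=O)c1c(OCOC)cc(COCOC)cc1OCOC | intermediate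
19 | 1-[2,6-dihydroxy-4-(hydroxymethyl)phenyl]ethan-1-one | CC(=O)c1c(O)cc(CO)cc1O | intermediate
20 | 1-{4-[(TBS-oxy)methyl]-2,6-dihydroxyphenyl}ethan-1-one | CC(=O)c1c(O)cc(CO[Si](C)(C)C(C)(C)C)cc1O | intermediate
21 | (E)-1-{4-[(TBS-oxy)methyl]-2,6-dihydroxyphenyl}-3-(dimethylamino)prop-2-en-1-one | CN(C)/C=C/C(=O)c1c(O)cc(CO[Si](C)(C)C(C)(C)C)cc1O | intermediate
22 | 7-[(TBS-oxy)methyl]-5-hydroxy-3-iodo-4H-chromen-4-one | O=c1c(I)coc2cc(CO[Si](C)(C)C(C)(C)C)cc(O)c12 | intermediate
23 | 7-[(TBS-oxy)methyl]-5-hydroxy-4-oxo-4H-chromene-3-carboxylic acid | OC(=O)c1coc2cc(CO[Si](C)(C)C(C)(C)C)cc(O)c2c1=O | intermediate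
24 | mixed anhydride of 23 with pivalic acid | CC(C)(C)C(=O)OC(=O)c1coc2cc(CO[Si](C)(C)C(C)(C)C)cc(O)c2c1=O | intermediate
25 | tetra-TBS cyclopenta[b]chromene-1,9-dione, exo,cis-fused to the oxabenzonorbornane (ketone on the CH next to the H-bearing bridgehead, chromone C2 on the CH next to the aryl-bearing bridgehead) | O=C1c2c(oc3cc(CO[Si](C)(C)C(C)(C)C)cc(O)c3c2=O)[C@H]2[C@@H]1[C@H]1O[C@]2(c2c(O[Si](C)(C)C(C)(C)C)cccc2O[Si](C)(C)C(C)(C)C)c2c(O[Si](C)(C)C(C)(C)C)cc(C)c(OCCC(C)(C)O)c21 | intermediate
26 | 1-methoxyvinyl carbinol from 25 (OH on the concave face) | COC(=C)[C@@]1(O)c2c(oc3cc(CO[Si](C)(C)C(C)(C)C)cc(O)c3c2=O)[C@H]2[C@@H]1[C@H]1O[C@]2(c2c(O[Si](C)(C)C(C)(C)C)cccc2O[Si](C)(C)C(C)(C)C)c2c(O[Si](C)(C)C(C)(C)C)cc(C)c(OCCC(C)(C)O)c21 | intermediate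
27 | tetra-TBS aspergichromone A | COC(=O)[C@@]1(O)c2c(oc3cc(CO[Si](C)(C)C(C)(C)C)cc(O)c3c2=O)[C@H]2[C@@H]1[C@H]1O[C@]2(c2c(O[Si](C)(C)C(C)(C)C)cccc2O[Si](C)(C)C(C)(C)C)c2c(O[Si](C)(C)C(C)(C)C)cc(C)c(OCCC(C)(C)O)c21 | intermediate
28 | aspergichromone A | COC(=O)[C@@]1(O)c2c(oc3cc(CO)cc(O)c3c2=O)[C@H]2[C@@H]1[C@H]1O[C@]2(c2c(O)cccc2O)c2c(O)cc(C)c(OCCC(C)(C)O)c21 | target

**Step count and risks**

Total step count: 19. Longest linear sequence: 12 steps (steps 1–5, 7–9, 16–19).

Steps most likely to fail:

1. Step 16 (new method). Acylpalladation may take the wrong regiochemistry, or beta-oxygen elimination (opening of the oxygen bridge) or decarbonylation of the acylpalladium may outrun the C–H palladation. The fallback uses known chemistry, sets out from sulfoxide 14 (whose sulfinyl group already marks the correct carbon) and returns at 25. Deprotonation alpha to sulfur (LiN(i-Pr)2, THF, −78 °C) and acylation with anhydride 24 (pre-treated with one equivalent of base for its phenol) should give the alpha-sulfinyl ketone F1. On warming, F1 should lose the sulfenic acid by syn-elimination to give the cross-conjugated dienone, the 2-acyl-oxabenzonorbornadiene F2. A Nazarov cyclization (Cu(OTf)2 or Sc(OTf)3 as catalyst, 1,2-dichloroethane, two-point binding to the 1,3-dicarbonyl) should then form the same C2–CH bond by conrotatory closure on the exo face. Loss of the C2 proton and endo protonation of the enol would lead back to 25. The acid lability of the oxygen bridge is the weak point of this alternative.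

2. Step 8. Facial and regiochemical selectivity of the sulfoxide Diels–Alder reaction may be poor and the diastereomers hard to separate. The fallback sets out from lactol 11 and returns at 15. Achiral phenyl vinyl sulfoxide is used under the same conditions to give the racemic adduct mixture F3, which is heated directly (toluene, 110 °C) to the racemic alkene F4. The enantiomers are then separated by preparative chromatography on a chiral stationary phase (amylose carbamate, supercritical CO2/2-propanol), giving 15 and its enantiomer F5.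

3. Step 7. Addition of a doubly ortho-substituted aryllithium to a doubly ortho-substituted aldehyde may be slow, so that silyl migration to the alkoxide or to the aryl carbanion competes. The fallback sets out from aldehyde 8 and returns at isobenzofuran 13 in step 8. Aldehyde 8 is isolated as its dimethyl acetal F6 (HC(OMe)3, PPTS, MeOH). After bromine–lithium exchange (n-BuLi, THF, −78 °C) and transmetalation with CeCl3, the less basic arylcerium is added to 10, which should give the hydroxy acetal F7 after a cold quench. F7 is not converted into 11 but taken directly into step 8, where the acid should turn it, with loss of methanol, into the same isobenzofuran 13.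

**Further compounds**

F1 | step 16 | alpha-sulfinyl ketone: 14 acylated on the sulfinyl-bearing carbon with the chromone-3-carbonyl group (acyl exo, sulfinyl endo) | C1[C@@]([S@@](=O)c3ccc(C)cc3)(C(=O)c3coc4cc(CO[Si](C)(C)C(C)(C)C)cc(O)c4c3=O)[C@H]2O[C@]1(c1c(O[Si](C)(C)C(C)(C)C)cccc1O[Si](C)(C)C(C)(C)C)c1c(O[Si](C)(C)C(C)(C)C)cc(C)c(OCCC(C)(C)O)c12
F2 | step 16 | dienone: 15 bearing the chromone-3-carbonyl group on the alkene carbon next to the H-bearing bridgehead | C1=C(C(=O)c3coc4cc(CO[Si](C)(C)C(C)(C)C)cc(O)c4c3=O)[C@H]2O[C@]1(c1c(O[Si](C)(C)C(C)(C)C)cccc1O[Si](C)(C)C(C)(C)C)c1c(O[Si](C)(C)C(C)(C)C)cc(C)c(OCCC(C)(C)O)c12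
F3 | step 8 | racemic phenylsulfinyl Diels–Alder adducts (isomer mixture, no descriptors) | C1C(S(=O)c3ccccc3)C2OC1(c1c(O[Si](C)(C)C(C)(C)C)cccc1O[Si](C)(C)C(C)(C)C)c1c(O[Si](C)(C)C(C)(C)C)cc(C)c(OCCC(C)(C)O)c12
F4 | step 8 | racemic 15 (no descriptors) | C1=CC2OC1(c1c(O[Si](C)(C)C(C)(C)C)cccc1O[Si](C)(C)C(C)(C)C)c1c(O[Si](C)(C)C(C)(C)C)cc(C)c(OCCC(C)(C)O)c12
F5 | step 8 | enantiomer of 15, (1R,4S) | C1=C[C@@H]2O[C@@]1(c1c(O[Si](C)(C)C(C)(C)C)cccc1O[Si](C)(C)C(C)(C)C)c1c(O[Si](C)(C)C(C)(C)C)cc(C)c(OCCC(C)(C)O)c12
F6 | step 7 | dimethyl acetal of 8 | COC(OC)c1c(Br)c(O[Si](C)(C)C(C)(C)C)cc(C)c1OCCC(C)(C)O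
F7 | step 7 | hydroxy acetal (racemic diaryl carbinol, no descriptor) | COC(OC)c1c(C(O)c2c(O[Si](C)(C)C(C)(C)C)cccc2O[Si](C)(C)C(C)(C)C)c(O[Si](C)(C)C(C)(C)C)cc(C)c1OCCC(C)(C)O
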